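Add free monomer and monomer in chains in a late row of the readings below, and a leftover stays short of the charge.

| flask | free monomer | protic impurity | initiator | remark | time |
|---|---|---|---|---|---|
| oak | 0.20 M | 0.028 M | 1 mM | run made earlier |  |
| larch | 0.20 M | 0.044 M | 1 mM | run made earlier |  |
| maple | 0.40 M | 0.020 M | 1 mM | run made earlier |  |
| flask | 0.20 M | 0.0200 M | 1.0 mM |  | 6.0 min |

| run | time / min | monomer in chains / % | free monomer / % |
|---|---|---|---|
| oak | 0.200 | 0.3 | 97.2 |
| oak | 0.500 | 0.3 | 94.0 |
| oak | 1.00 | 1.3 | 89.4 |
| oak | 1.50 | 2.7 | 86.5 |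
| oak | 2.00 | 4.1 | 83.5 |
| oak | 3.00 | 7.4 | 79.5 |
| oak | 4.00 | 11.0 | 75.1 |
| larch | 0.500 | 0.7 | 90.7 |
| larch | 1.00 | 0.9 | 84.5 |
| larch | 1.50 | 2.3 | 81.2 |
| larch | 2.00 | 3.8 | 77.6 |
| larch | 2.50 | 5.0 | 74.9 |
| larch | 3.00 | 6.1 | 72.8 |
| larch | 4.00 | 10.4 | 68.7 |
| maple | 0.250 | 0.1 | 97.4 |
| maple | 0.500 | 1.2 | 96.2 |
| maple | 1.00 | 2.0 | 93.5 |
| maple | 2.00 | 5.9 | 88.6 |
| maple | 4.00 | 15.6 | 79.4 |

(standard deviation of a reading: 0.3 percentage points)

- the average divides the monomer in chains by the number of chains begun, living and dead together
- the earlier runs do not show the number of chains; that part of a forecast is a guess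

- average number of monomer units in a chain (chains begun, living or dead) at 6.0 min
- part of the free monomer that has reacted at 6.0 min

I read the last row of each run. The leftover is 13.9% in oak, 20.9% in larch and 5.00% in maple. Protic impurity over free monomer, as charged, is 14.0%, 22.0% and 5.00%. So I take it that impurity removes free monomer one for one. In the flask that toll is 10.0%.

The rest is growth, which looks pseudo-first-order in free monomer. Between 3.00 min and 4.00 min oak gives 0.0466 min⁻¹; this is g, the monomer entering chains per minute per free monomer. It is a reading, with scatter, and it stands for the growing chains, a concentration I cannot read. Between 1.00 min and 2.00 min oak gave 0.0324 min⁻¹, so oak's g reads as rising.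

For the flask I start from oak's chains at 4.00 min, subtract the toll, and hold g. That leaves 72.0% free monomer, so c is 28.0%, a little low if g keeps rising. If every initiator began a chain, dp is 36.1; that part is a guess.

The forecast gives 45 and 31%, above my numbers, and says “Chain count is a guess”.

The flask gives dp 53.8 and c 29.3%.

    free monomer + initiator → living end + monomer in chains (k = 2.06 M⁻¹ min⁻¹)
    protic impurity + free monomer → quenched substrate (k = 5.22 M⁻¹ min⁻¹)
    free monomer + initiator → spent initiator (k = 0.624 M⁻¹ min⁻¹)
    free monomer + living end → monomer in chains + living end, rate k4*[living end]*[free monomer] (k = 75.2 M⁻¹ min⁻¹)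

At 3.55 min the flask's growth step uses free monomer 12 times as fast as quenching, and at 6.00 min 96 times as fast, with 0.538% of the impurity charge left. In the flask, the growth step's half-life of free monomer of 15 min at the earlier moment is a g of 0.0471 min⁻¹. A neighbour flask has 4.00 times the initiator; I scale my g to 0.186 min⁻¹, and the whole fall I reckoned after the toll by the same factor, which leaves 36.8% free monomer, and that neighbour holds 35.6%.

(The runs were computed with made-up constants.)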